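**Plan**
- Retrosynthetic cuts, in order: Boc and ketal removal; the C9b–CH=CH alkene back to CH2–CH(OAc); the bond between the amide carbonyl carbon and its α-carbon on the C9b arm (this opens the 20-membered ring); the aryl C8–vinyl bond of the cinnamamide; the C4a–O bond; the C9b–CH2 bond; the aryl–cyclohexene bond.
- Enabling feature: C9b of the hexahydrodibenzofuran carries a two-carbon arm whose outer carbon is bonded to an amide carbonyl carbon. A formylmethyl group on C9b and an isocyanide on the butyl nitrogen of the polyamine chain can therefore be joined at exactly that C–C bond.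
- Forward order: aryl cyclohexenone, allylic alcohol, quaternary C9b by Claisen rearrangement, enone, dihydrofuran ring by oxa-Michael closure, ketal and aldehyde arm, chain attached at C8 by Heck coupling, isocyanide, macrocycle by Passerini reaction, E-enamide, deprotection.
- Stereochemistry: C9b comes from a CBS reduction relayed by a suprafacial [3,3] shift; C4a follows from the cis-only ring closure; the cinnamamide alkene is E from the Heck reaction and the C9b-side alkene is E from a selenoxide syn-elimination.

Key step: step 15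

Assumption: the target is made as the free base with the cis ring fusion (4aR,9bS) read from the SMILES. Atom numbers follow dibenzofuran (O5, C4a, C9b; C8 is the aryl carbon para to O5).

**Route**

Step 1
Reactants: 1 2,4-dibromoanisole; 2 3-ethoxycyclohex-2-en-1-one
Product: 5 3-(5-bromo-2-methoxyphenyl)cyclohex-2-en-1-one, via aryllithium 3 (not isolated), via lithium alkoxide adduct 4 (not isolated)
Conditions: n-BuLi, Et2O, −78 °C; add 2, −78 → 0 °C; 2 M HCl, rt
Reagents that add atoms: water, O
Why: Bromine–lithium exchange takes the bromine ortho to the methoxy group, where the ether oxygen stabilises the aryllithium, the aryllithium adds 1,2 to the vinylogous ester, and aqueous acid ionises the tertiary allylic alkoxide and hydrolyses the enol ether to the transposed enone (Stork–Danheiser sequence).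

Step 2
Reactants: 5 3-(5-bromo-2-methoxyphenyl)cyclohex-2-en-1-one
Product: 6 (1S)-3-(5-bromo-2-methoxyphenyl)cyclohex-2-en-1-ol
Conditions: (R)-2-methyl-CBS-oxazaborolidine (10 mol%), BH3·SMe2, THF, −20 °C; MeOH quench
Reagents that add atoms: none
Why: In this Corey–Bakshi–Shibata reduction the (R)-oxazaborolidine–borane complex binds the ketone with the alkenyl carbon as the large group and delivers hydride to one carbonyl face, which should set C1 as S.

Step 3
Reactants: 6 (1S)-3-(5-bromo-2-methoxyphenyl)cyclohex-2-en-1-ol; 7 N,N-dimethylacetamide dimethyl acetal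
Product: 9 2-[(1R)-1-(5-bromo-2-methoxyphenyl)cyclohex-2-en-1-yl]-N,N-dimethylacetamide, via ketene N,O-acetal 8 (not isolated)
Conditions: 7 (5 equiv), xylene, 140 °C, MeOH distilled off
Reagents that add atoms: none
Why: In this Eschenmoser–Claisen rearrangement, alcohol exchange and loss of methanol give ketene N,O-acetal 8, whose [3,3] shift forms the benzylic quaternary carbon on the ring face that carried the C–O bond, so the S carbinol configuration is passed suprafacially to the R quaternary centre.

Step 4
Reactants: 9 2-[(1R)-1-(5-bromo-2-methoxyphenyl)cyclohex-2-en-1-yl]-N,N-dimethylacetamide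
Product: 10 2-[(1R)-1-(5-bromo-2-methoxyphenyl)-4-oxocyclohex-2-en-1-yl]-N,N-dimethylacetamide
Conditions: CrO3, 3,5-dimethylpyrazole, CH2Cl2, −20 °C
Reagents that add atoms: CrO3, O=[Cr](=O)=O
Why: Allylic oxidation with the CrO3–3,5-dimethylpyrazole complex can only attack the single allylic methylene, the other allylic position being quaternary, and so gives the 4,4-disubstituted cyclohexenone without touching the stereocentre.

Step 5
Reactants: 10 2-[(1R)-1-(5-bromo-2-methoxyphenyl)-4-oxocyclohex-2-en-1-yl]-N,N-dimethylacetamide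
Product: 12 2-[(4aR,9bS)-8-bromo-3-oxo-1,2,3,4,4a,9b-hexahydrodibenzofuran-9b-yl]-N,N-dimethylacetamide, via phenol 11 (not isolated)
Conditions: BBr3, CH2Cl2, −78 → 0 °C; aq NaHCO3; then Et3N, CH2Cl2, rt
Reagents that add atoms: none
Why: BBr3 cleaves the aryl methyl ether and phenol 11 adds to the enone β-carbon in a 5-exo-trig oxa-Michael reaction, in which the aryl tether reaches only the ring face it sits on, so C4a forms with the cis fusion (4aR) dictated by the quaternary centre.

Step 6
Reactants: 12 2-[(4aR,9bS)-8-bromo-3-oxo-1,2,3,4,4a,9b-hexahydrodibenzofuran-9b-yl]-N,N-dimethylacetamide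
Product: 13 2-[(4aR,9bS)-8-bromo-3,3-ethylenedioxy-1,2,3,4,4a,9b-hexahydrodibenzofuran-9b-yl]-N,N-dimethylacetamide
Conditions: (TMSOCH2)2, TMSOTf (cat.), CH2Cl2, −78 → −20 °C; pyridine quench
Reagents that add atoms: 1,2-bis(trimethylsilyloxy)ethane, C[Si](C)(C)OCCO[Si](C)(C)C
Why: Noyori ketalisation forms the dioxolane at low temperature under aprotic conditions, which avoids acid-promoted β-elimination of the aryloxy group, and the ketal then shields the ketone from hydride and base in later steps.

Step 7
Reactants: 13 2-[(4aR,9bS)-8-bromo-3,3-ethylenedioxy-1,2,3,4,4a,9b-hexahydrodibenzofuran-9b-yl]-N,N-dimethylacetamide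
Product: 15 2-[(4aR,9bS)-8-bromo-3,3-ethylenedioxy-1,2,3,4,4a,9b-hexahydrodibenzofuran-9b-yl]acetaldehyde, via zirconium hemiaminal 14 (not isolated)
Conditions: Cp2Zr(H)Cl (1.5 equiv), THF, rt; H2O/silica work-up
Reagents that add atoms: none
Why: Schwartz hydrozirconation of the tertiary amide carbonyl stops at O-zirconated hemiaminal 14, which releases the aldehyde and dimethylamine on aqueous work-up without over-reduction, while ketal, aryl bromide and both stereocentres are untouched.

Step 8
Reactants: 16 butane-1,4-diamine; 17 acrylonitrile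
Product: 18 3-[(4-aminobutyl)amino]propanenitrile
Conditions: 16 (5 equiv), MeOH, 0 °C → rt; excess 16 distilled off
Reagents that add atoms: none
Why: In this aza-Michael addition (cyanoethylation) one amino group of the diamine, used in excess to suppress double addition, adds to acrylonitrile and so differentiates the two ends of the future spermidine chain.

Step 9
Reactants: 18 3-[(4-aminobutyl)amino]propanenitrile; 19 ethyl formate
Product: 20 N-{4-[(2-cyanoethyl)amino]butyl}formamide
Conditions: 19 (solvent), 0 °C → rt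
Reagents that add atoms: none
Why: Aminolysis of the formate ester should formylate the unhindered primary amine much faster than the secondary amine, which is branched and made less nucleophilic by the β-cyano group.

Step 10
Reactants: 20 N-{4-[(2-cyanoethyl)amino]butyl}formamide
Product: 21 tert-butyl (2-cyanoethyl)(4-formamidobutyl)carbamate
Conditions: Boc2O, CH2Cl2, rt
Reagents that add atoms: di-tert-butyl dicarbonate, CC(C)(C)OC(=O)OC(=O)OC(C)(C)C
Why: Carbamate formation (N-acylation) takes place at the remaining secondary amine, the formamide N–H being unreactive toward Boc2O without an acylation catalyst.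

Step 11
Reactants: 21 tert-butyl (2-cyanoethyl)(4-formamidobutyl)carbamate
Product: 22 tert-butyl (3-aminopropyl)(4-formamidobutyl)carbamate
Conditions: H2 (4 bar), Raney Ni, NH3/MeOH, rt
Reagents that add atoms: none
Why: Catalytic hydrogenation of the nitrile, with ammonia suppressing secondary amine formation, gives the primary amine while formamide and carbamate stay intact.

Step 12
Reactants: 22 tert-butyl (3-aminopropyl)(4-formamidobutyl)carbamate; 23 acryloyl chloride
Product: 24 tert-butyl (3-acrylamidopropyl)(4-formamidobutyl)carbamate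
Conditions: Et3N, CH2Cl2, −20 → 0 °C
Reagents that add atoms: none
Why: N-Acylation of the primary amine by the acid chloride at low temperature gives the acrylamide before conjugate addition of the amine can compete.

Step 13
Reactants: 15 2-[(4aR,9bS)-8-bromo-3,3-ethylenedioxy-1,2,3,4,4a,9b-hexahydrodibenzofuran-9b-yl]acetaldehyde; 24 tert-butyl (3-acrylamidopropyl)(4-formamidobutyl)carbamate
Product: 25 tert-butyl {3-[(E)-3-{(4aR,9bS)-3,3-ethylenedioxy-9b-(2-oxoethyl)-1,2,3,4,4a,9b-hexahydrodibenzofuran-8-yl}acrylamido]propyl}(4-formamidobutyl)carbamate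
Conditions: Pd(OAc)2 (5 mol%), P(o-tol)3 (15 mol%), Et3N, DMF, 90 °C
Reagents that add atoms: none
Why: In this Mizoroki–Heck reaction, oxidative addition of zerovalent palladium into the aryl bromide, syn insertion of the acrylamide at its terminal carbon and syn β-hydride elimination give the E-cinnamamide, and the weak amine base should leave the hindered aldehyde, ketal and carbamate intact.

Step 14
Reactants: 25 tert-butyl {3-[(E)-3-{(4aR,9bS)-3,3-ethylenedioxy-9b-(2-oxoethyl)-1,2,3,4,4a,9b-hexahydrodibenzofuran-8-yl}acrylamido]propyl}(4-formamidobutyl)carbamate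
Product: 26 tert-butyl {3-[(E)-3-{(4aR,9bS)-3,3-ethylenedioxy-9b-(2-oxoethyl)-1,2,3,4,4a,9b-hexahydrodibenzofuran-8-yl}acrylamido]propyl}(4-isocyanobutyl)carbamate
Conditions: Burgess reagent (1.5 equiv), CH2Cl2, rt; used at once
Reagents that add atoms: none
Why: Dehydration of the secondary formamide with the Burgess reagent gives the isocyanide under neutral conditions that spare the aldehyde, the secondary amide, the carbamate and the ketal.

Step 15
Reactants: 26 tert-butyl {3-[(E)-3-{(4aR,9bS)-3,3-ethylenedioxy-9b-(2-oxoethyl)-1,2,3,4,4a,9b-hexahydrodibenzofuran-8-yl}acrylamido]propyl}(4-isocyanobutyl)carbamate; 27 acetic acid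
Product: 29 macrocyclic α-acetoxy lactam on the (4aR,9bS) 3-ethylene ketal core, 20-membered ring C9b–CH2–CH(OAc)–C(=O)NH–(CH2)4–N(Boc)–(CH2)3–NH–C(=O)–CH=CH–C8 with E-cinnamamide (both epimers at the acetoxy carbon), via acyl imidate 28 (not isolated)
Conditions: 27 (10 equiv), CH2Cl2, 35 °C; 26 added by syringe pump over 24 h to about 1 mM
Reagents that add atoms: none
Why: Acetic acid hydrogen-bonds to the aldehyde oxygen, the isocyanide carbon at the chain end adds to the aldehyde carbon while acetate adds to the same isocyanide carbon (α-addition), and acyl imidate 28 passes its acetyl group to the new hydroxyl oxygen to leave the α-acetoxy secondary amide. This is a Passerini three-component reaction run as a ring closure, the closest known cases being Passerini and Ugi macrocyclisations of bifunctional isocyanide and carbonyl building blocks. The 20-membered ring closes end-to-end in the C–C bond-forming event itself, the formylmethyl carbon on C9b being attacked by the isocyanide that hangs from the C8 cinnamamide chain. The acetoxy-bearing carbon forms without control, which is accepted because both epimers give the same alkene in step 19, while C4a and C9b are not touched. The step needs ring closure to win over chain growth: slow addition keeps 26 near millimolar concentration while excess acetic acid keeps the α-addition fast, the rigid E-cinnamamide and the tricyclic core bring the two ends closer, and the aprotic, weakly polar solvent favours the concerted Passerini pathway. Ketal, Boc carbamate and both amide N–H groups are inert to dilute acetic acid.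

Step 16
Reactants: 29 macrocyclic α-acetoxy lactam
Product: 30 macrocyclic α-hydroxy lactam (CH2–CH(OH)–C(=O)NH on C9b, both epimers; N-Boc, ketal, E-cinnamamide, 4aR,9bS)
Conditions: K2CO3 (0.2 equiv), MeOH, 0 °C → rt
Reagents that add atoms: none
Why: Base-catalysed transesterification removes the acetate as methyl acetate, and amides, carbamate and ketal are stable to methanolic K2CO3.

Step 17
Reactants: 30 macrocyclic α-hydroxy lactam
Product: 31 macrocyclic α-mesyloxy lactam (CH2–CH(OMs)–C(=O)NH on C9b, both epimers)
Conditions: MsCl, Et3N, CH2Cl2, 0 °C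
Reagents that add atoms: methanesulfonyl chloride, CS(=O)(=O)Cl
Why: O-Sulfonylation of the secondary alcohol turns the α-hydroxy group into a leaving group that the adjacent amide carbonyl activates toward substitution.

Step 18
Reactants: 31 macrocyclic α-mesyloxy lactam
Product: 32 macrocyclic α-(phenylseleno) lactam (CH2–CH(SePh)–C(=O)NH on C9b, both epimers)
Conditions: PhSeSePh, NaBH4, EtOH/THF, 0 °C; then 31, 0 °C → rt
Reagents that add atoms: diphenyl diselenide, c1ccccc1[Se][Se]c1ccccc1
Why: SN2 displacement at the carbonyl-activated α-carbon by the soft, weakly basic benzeneselenolate gives the α-seleno amide with inversion of each epimer, which is immaterial because the centre is removed in the next step.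

Step 19
Reactants: 32 macrocyclic α-(phenylseleno) lactam
Product: 34 N-Boc 3-ethylene ketal of the target (C9b–CH=CH–C(=O)NH E, cinnamamide E, 4aR,9bS), via selenoxide 33 (not isolated)
Conditions: 30% aq H2O2, pyridine, CH2Cl2/THF, 0 °C → rt
Reagents that add atoms: none
Why: Oxidation gives selenoxide 33, which undergoes selenoxide syn-elimination through a five-membered cyclic transition state using the only β-hydrogens (the CH2 on C9b) and should give the conjugated E-alkene from either epimer.

Step 20
Reactants: 34 N-Boc 3-ethylene ketal of the target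
Product: 35 CNP0415009.1, (4aR,9bS) free base
Conditions: TFA/H2O (9:1), 0 °C → rt; aq NaHCO3 work-up
Reagents that add atoms: water, O
Why: Acidolysis removes the Boc group as isobutene and carbon dioxide and hydrolyses the dioxolane to the ketone in one operation, and the cis-fused β-aryloxy ketone and both E-enamides are stable to aqueous acid and to the bicarbonate work-up that frees the secondary amine.

**Compound list**

1 | 2,4-dibromoanisole | COc1ccc(Br)cc1Br | starting material
2 | 3-ethoxycyclohex-2-en-1-one | CCOC1=CC(=O)CCC1 | starting material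
3 | (5-bromo-2-methoxyphenyl)lithium | COc1ccc(Br)cc1[Li] | intermediate
4 | lithium 1-(5-bromo-2-methoxyphenyl)-3-ethoxycyclohex-2-en-1-olate | [Li+].[O-]C1(c2cc(Br)ccc2OC)C=C(OCC)CCC1 | intermediate
5 | 3-(5-bromo-2-methoxyphenyl)cyclohex-2-en-1-one | O=C1C=C(c2cc(Br)ccc2OC)CCC1 | intermediate
6 | (1S)-3-(5-bromo-2-methoxyphenyl)cyclohex-2-en-1-ol | O[C@@H]1C=C(c2cc(Br)ccc2OC)CCC1 | intermediate
7 | N,N-dimethylacetamide dimethyl acetal | CC(OC)(OC)N(C)C | starting material
8 | 1-{[(1S)-3-(5-bromo-2-methoxyphenyl)cyclohex-2-en-1-yl]oxy}-N,N-dimethylethenamine (ketene N,O-acetal) | C=C(N(C)C)O[C@@H]1C=C(c2cc(Br)ccc2OC)CCC1 | intermediate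
9 | 2-[(1R)-1-(5-bromo-2-methoxyphenyl)cyclohex-2-en-1-yl]-N,N-dimethylacetamide | CN(C)C(=O)C[C@@]1(c2cc(Br)ccc2OC)C=CCCC1 | intermediate
10 | 2-[(1R)-1-(5-bromo-2-methoxyphenyl)-4-oxocyclohex-2-en-1-yl]-N,N-dimethylacetamide | CN(C)C(=O)C[C@@]1(c2cc(Br)ccc2OC)C=CC(=O)CC1 | intermediate
11 | 2-[(1R)-1-(5-bromo-2-hydroxyphenyl)-4-oxocyclohex-2-en-1-yl]-N,N-dimethylacetamide | CN(C)C(=O)C[C@@]1(c2cc(Br)ccc2O)C=CC(=O)CC1 | intermediate
12 | 2-[(4aR,9bS)-8-bromo-3-oxo-1,2,3,4,4a,9b-hexahydrodibenzofuran-9b-yl]-N,N-dimethylacetamide | O=C1CC[C@]2(CC(=O)N(C)C)c3cc(Br)ccc3O[C@@H]2C1 | intermediate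
13 | 2-[(4aR,9bS)-8-bromo-3,3-ethylenedioxy-1,2,3,4,4a,9b-hexahydrodibenzofuran-9b-yl]-N,N-dimethylacetamide | O1CCOC12CC[C@]3(CC(=O)N(C)C)c4cc(Br)ccc4O[C@@H]3C2 | intermediate
14 | O-[chlorobis(cyclopentadienyl)zirconio] hemiaminal of 13 (arm CH2–CH(NMe2)–O–Zr(Cl)Cp2) | O1CCOC12CC[C@]3(CC(N(C)C)O[Zr](Cl)(C5C=CC=C5)C5C=CC=C5)c4cc(Br)ccc4O[C@@H]3C2 | intermediate
15 | 2-[(4aR,9bS)-8-bromo-3,3-ethylenedioxy-1,2,3,4,4a,9b-hexahydrodibenzofuran-9b-yl]acetaldehyde | O1CCOC12CC[C@]3(CC=O)c4cc(Br)ccc4O[C@@H]3C2 | intermediate
16 | butane-1,4-diamine | NCCCCN | starting material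
17 | acrylonitrile | C=CC#N | starting material
18 | 3-[(4-aminobutyl)amino]propanenitrile | N#CCCNCCCCN | intermediate
19 | ethyl formate | CCOC=O | starting material
20 | N-{4-[(2-cyanoethyl)amino]butyl}formamide | N#CCCNCCCCNC=O | intermediate
21 | tert-butyl (2-cyanoethyl)(4-formamidobutyl)carbamate | N#CCCN(CCCCNC=O)C(=O)OC(C)(C)C | intermediate
22 | tert-butyl (3-aminopropyl)(4-formamidobutyl)carbamate | NCCCN(CCCCNC=O)C(=O)OC(C)(C)C | intermediate
23 | acryloyl chloride | C=CC(=O)Cl | starting material
24 | tert-butyl (3-acrylamidopropyl)(4-formamidobutyl)carbamate | C=CC(=O)NCCCN(CCCCNC=O)C(=O)OC(C)(C)C | intermediate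
25 | tert-butyl {3-[(E)-3-{(4aR,9bS)-3,3-ethylenedioxy-9b-(2-oxoethyl)-1,2,3,4,4a,9b-hexahydrodibenzofuran-8-yl}acrylamido]propyl}(4-formamidobutyl)carbamate | O1CCOC12CC[C@]3(CC=O)c4cc(/C=C/C(=O)NCCCN(CCCCNC=O)C(=O)OC(C)(C)C)ccc4O[C@@H]3C2 | intermediate
26 | tert-butyl {3-[(E)-3-{(4aR,9bS)-3,3-ethylenedioxy-9b-(2-oxoethyl)-1,2,3,4,4a,9b-hexahydrodibenzofuran-8-yl}acrylamido]propyl}(4-isocyanobutyl)carbamate | O1CCOC12CC[C@]3(CC=O)c4cc(/C=C/C(=O)NCCCN(CCCC[N+]#[C-])C(=O)OC(C)(C)C)ccc4O[C@@H]3C2 | intermediate
27 | acetic acid | CC(=O)O | starting material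
28 | macrocyclic O-acetyl imidate with free α-hydroxyl (C9b–CH2–CH(OH)–C(OAc)=N–(CH2)4–; N-Boc, ketal, E-cinnamamide, 4aR,9bS) | O1CCOC12CC[C@]34CC(O)C(OC(C)=O)=NCCCCN(C(=O)OC(C)(C)C)CCCNC(=O)/C=C/c5ccc(c3c5)O[C@@H]4C2 | intermediate
29 | macrocyclic α-acetoxy lactam (C9b–CH2–CH(OAc)–C(=O)NH–(CH2)4–N(Boc)–(CH2)3–NH–C(=O)–CH=CH–C8, E; 3-ethylene ketal; 4aR,9bS; both epimers at the acetoxy carbon) | O1CCOC12CC[C@]34CC(OC(C)=O)C(=O)NCCCCN(C(=O)OC(C)(C)C)CCCNC(=O)/C=C/c5ccc(c3c5)O[C@@H]4C2 | intermediate
30 | macrocyclic α-hydroxy lactam (as 29 with OH in place of OAc) | O1CCOC12CC[C@]34CC(O)C(=O)NCCCCN(C(=O)OC(C)(C)C)CCCNC(=O)/C=C/c5ccc(c3c5)O[C@@H]4C2 | intermediate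
31 | macrocyclic α-mesyloxy lactam (as 29 with OMs in place of OAc) | O1CCOC12CC[C@]34CC(OS(C)(=O)=O)C(=O)NCCCCN(C(=O)OC(C)(C)C)CCCNC(=O)/C=C/c5ccc(c3c5)O[C@@H]4C2 | intermediate
32 | macrocyclic α-(phenylseleno) lactam (as 29 with SePh in place of OAc) | O1CCOC12CC[C@]34CC([Se]c6ccccc6)C(=O)NCCCCN(C(=O)OC(C)(C)C)CCCNC(=O)/C=C/c5ccc(c3c5)O[C@@H]4C2 | intermediate
33 | selenoxide of 32 | O1CCOC12CC[C@]34CC([Se](=O)c6ccccc6)C(=O)NCCCCN(C(=O)OC(C)(C)C)CCCNC(=O)/C=C/c5ccc(c3c5)O[C@@H]4C2 | intermediate
34 | N-Boc 3-ethylene ketal of the target (both enamides E; 4aR,9bS) | O1CCOC12CC[C@]34/C=C/C(=O)NCCCCN(C(=O)OC(C)(C)C)CCCNC(=O)/C=C/c5ccc(c3c5)O[C@@H]4C2 | intermediate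
35 | CNP0415009.1: 20-membered bis-E-enamide macrocycle bridging C9b and C8 of (4aR,9bS)-1,2,4,4a-tetrahydrodibenzofuran-3(9bH)-one through –CH=CH–C(=O)NH–(CH2)4–NH–(CH2)3–NH–C(=O)–CH=CH– | O=C1CC[C@]23/C=C/C(=O)NCCCCNCCCNC(=O)/C=C/c4ccc(c2c4)O[C@@H]3C1 | target

**Totals and risks**

Total step count: 20. Longest linear sequence: 15 steps (steps 1–7, then 13–20); the chain fragment takes steps 8–12.

Steps most likely to fail:

1. Step 15. Chain growth by intermolecular α-addition, or slow hydration of the isocyanide, may outrun closure of the 20-membered ring. The fallback keeps the Passerini bond but forms it between two molecules and closes the ring at the C8–vinyl bond instead. It sets out from 15 and 24 and comes back to the route at 29. Fragment 24 is dehydrated with the Burgess reagent to tert-butyl (3-acrylamidopropyl)(4-isocyanobutyl)carbamate F1. Bromo aldehyde 15, F1 and acetic acid 27 are combined at about 1 M in CH2Cl2 to give the open-chain α-acetoxy amide with aryl bromide and terminal acrylamide F2. An intramolecular Heck reaction of F2 (Pd(OAc)2, P(o-tol)3, Et3N, MeCN, high dilution, 80 °C) then closes the macrocycle to 29.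

2. Step 13. Aldol condensation or decomposition of the enolisable aldehyde may occur under the hot amine and palladium conditions that the electron-rich aryl bromide requires. The fallback carries the arm as an alcohol through the coupling. It sets out from 13 and comes back at 25. Amide 13 is reduced with LiEt3BH (THF, 0 °C) to 2-[(4aR,9bS)-8-bromo-3,3-ethylenedioxy-1,2,3,4,4a,9b-hexahydrodibenzofuran-9b-yl]ethanol F3. F3 is coupled with 24 under the Heck conditions of step 13 to the corresponding hydroxyethyl E-cinnamamide formamide F4. Dess–Martin periodinane (CH2Cl2, rt) oxidises F4 to 25.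

3. Step 18. Substitution at the secondary carbon next to the neopentyl-like CH2 may be sluggish, and attack at sulfur would return alcohol 30. The fallback replaces substitution and syn-elimination by a direct anti-elimination. It sets out from 31 and comes back at 34. Mesylate 31 is heated with DBU in toluene (80 °C), an E2 loss of methanesulfonic acid of the kind known for α-sulfonyloxy carbonyl compounds, which gives 34 directly and creates no new compound (F0).

**Further compounds**

F1 | step 15 | tert-butyl (3-acrylamidopropyl)(4-isocyanobutyl)carbamate | C=CC(=O)NCCCN(CCCC[N+]#[C-])C(=O)OC(C)(C)C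
F2 | step 15 | open-chain α-acetoxy amide from 15, F1 and acetic acid (aryl bromide and terminal acrylamide retained; 4aR,9bS; both epimers at the acetoxy carbon) | O1CCOC12CC[C@]3(CC(OC(C)=O)C(=O)NCCCCN(CCCNC(=O)C=C)C(=O)OC(C)(C)C)c4cc(Br)ccc4O[C@@H]3C2
F3 | step 13 | 2-[(4aR,9bS)-8-bromo-3,3-ethylenedioxy-1,2,3,4,4a,9b-hexahydrodibenzofuran-9b-yl]ethanol | O1CCOC12CC[C@]3(CCO)c4cc(Br)ccc4O[C@@H]3C2
F4 | step 13 | tert-butyl {3-[(E)-3-{(4aR,9bS)-3,3-ethylenedioxy-9b-(2-hydroxyethyl)-1,2,3,4,4a,9b-hexahydrodibenzofuran-8-yl}acrylamido]propyl}(4-formamidobutyl)carbamate | O1CCOC12CC[C@]3(CCO)c4cc(/C=C/C(=O)NCCCN(CCCCNC=O)C(=O)OC(C)(C)C)ccc4O[C@@H]3C2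
F0 | step 18 | none | none
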